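**Retrosynthetic overview**
- The 11-acetate is put on last; before that the 11-O-TBS ether of PGE3 1,15-lactone is unmasked.
- The 13-membered lactone ring is closed at C5–C6 by ring-closing alkyne metathesis of a diyne ester, then Lindlar reduction gives the 5Z alkene; the C1–O15 ester bond comes from a simple esterification with hept-5-ynoic acid.
- C8 and C12 are set in a three-component coupling: (R)-4-silyloxycyclopentenone, the ω-chain vinylmetal and 1-iodobut-2-yne.
- The enone (C11) comes from a lipase desymmetrisation of meso-cyclopent-4-ene-1,3-diol; the ω-chain (C15) comes from a BINOL/Ti(OiPr)4-catalysed allylation of 3-(trimethylsilyl)propynal, a Z-Wittig reaction and hydrozirconation–iodination.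
- Ring order: the five-membered ring is present from the start; the macrolactone ring is formed late.

Assumption: compounds 1, 9, 14 and 16 and all reagents named are taken as commercially available; all four starting materials are achiral (9 is a meso compound).

**ω-Chain iodide**

Step 1
Reactants: 1 3-(trimethylsilyl)prop-2-ynal
Product: 2 (S)-1-(trimethylsilyl)hex-5-en-1-yn-3-ol
Conditions: (S)-BINOL (10 mol%), Ti(OiPr)4 (10 mol%), 4 Å MS, CH2Cl2, −20 °C; aq. NaHCO3
Reagents that add atoms: allyltributylstannane, C=CC[Sn](CCCC)(CCCC)CCCC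
Why: Keck asymmetric allylation, in which the (S)-BINOL–titanium Lewis acid directs allyl transfer to the Si face of the ynal and gives the (S)-carbinol (future C15) in about 90–95% ee, the minor enantiomer being removed after step 13 as a separable diastereomer.

Step 2
Reactants: 2 (S)-1-(trimethylsilyl)hex-5-en-1-yn-3-ol
Product: 3 (S)-triethyl{[1-(trimethylsilyl)hex-5-en-1-yn-3-yl]oxy}silane
Conditions: TESCl, imidazole, CH2Cl2, 0 °C to rt
Reagents that add atoms: chlorotriethylsilane, CC[Si](Cl)(CC)CC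
Why: Imidazole-promoted silylation of a secondary alcohol; TES is chosen because it can later be removed in the presence of a TBS ether.

Step 3
Reactants: 3 (S)-triethyl{[1-(trimethylsilyl)hex-5-en-1-yn-3-yl]oxy}silane
Product: 4 (S)-3-(triethylsilyloxy)-5-(trimethylsilyl)pent-4-ynal
Conditions: OsO4 (2 mol%), NaIO4, 2,6-lutidine, dioxane/H2O (3:1), 25 °C
Reagents that add atoms: sodium periodate, [Na+].[O-]I(=O)(=O)=O (oxygen relayed through catalytic osmium tetroxide, O=[Os](=O)(=O)=O)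
Why: Lemieux–Johnson oxidative cleavage, in which OsO4 dihydroxylates only the terminal alkene (the silyl alkyne is inert) and periodate cleaves the diol, with lutidine buffering the mixture so the TES ether survives.

Step 4
Reactants: 4 (S)-3-(triethylsilyloxy)-5-(trimethylsilyl)pent-4-ynal
Product: 5 (S,Z)-triethyl{[1-(trimethylsilyl)oct-5-en-1-yn-3-yl]oxy}silane
Conditions: n-PrPPh3Br, NaN(SiMe3)2, THF, 0 °C; then 4, −78 °C to rt
Reagents that add atoms: propyltriphenylphosphonium bromide, CCC[P+](c1ccccc1)(c1ccccc1)c1ccccc1.[Br-]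
Why: Z-selective Wittig olefination with a non-stabilised ylide under salt-free conditions (kinetic cis-oxaphosphetane) sets the 17Z alkene, and carbonyl addition at −78 °C is faster than β-elimination of the silyloxy group.

Step 5
Reactants: 5 (S,Z)-triethyl{[1-(trimethylsilyl)oct-5-en-1-yn-3-yl]oxy}silane
Product: 6 (S,Z)-triethyl(oct-5-en-1-yn-3-yloxy)silane
Conditions: K2CO3, MeOH, 0 °C to rt, 1 h
Reagents that add atoms: none
Why: Methoxide-mediated protiodesilylation of the C(sp)–Si bond, to which a secondary TES ether is stable at this temperature.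

Step 6
Reactants: 6 (S,Z)-triethyl(oct-5-en-1-yn-3-yloxy)silane
Product: 8 (3S,1E,5Z)-triethyl[(1-iodoocta-1,5-dien-3-yl)oxy]silane, via vinylzirconocene chloride 7 (not isolated)
Conditions: Cp2Zr(H)Cl, THF, 25 °C, dark; then I2, 0 °C; aq. Na2S2O3
Reagents that add atoms: iodine, II
Why: Schwartz hydrozirconation adds Zr–H syn with zirconium on the terminal carbon (the internal Z alkene reacts far more slowly), and iodinolysis with retention gives the pure E vinyl iodide.

**Enone**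

Step 7
Reactants: 9 cis-cyclopent-4-ene-1,3-diol (meso)
Product: 10 (1S,4R)-4-hydroxycyclopent-2-en-1-yl acetate
Conditions: lipase (porcine pancreatic lipase), vinyl acetate, Et3N (cat.), THF, 25 °C; filter
Reagents that add atoms: vinyl acetate, C=COC(C)=O
Why: Lipase-catalysed enantiotopos-selective transesterification (desymmetrisation), in which the enzyme acylates only the S-configured carbinol through its acyl-enzyme intermediate, is made irreversible by tautomerisation of vinyl alcohol and leaves the free hydroxyl on the R carbon (future C11) in >98% ee.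

Step 8
Reactants: 10 (1S,4R)-4-hydroxycyclopent-2-en-1-yl acetate
Product: 11 (1S,4R)-4-(tert-butyldimethylsilyloxy)cyclopent-2-en-1-yl acetate
Conditions: TBSCl, imidazole, DMF, rt
Reagents that add atoms: tert-butyldimethylsilyl chloride, CC(C)(C)[Si](C)(C)Cl
Why: Standard imidazole-promoted silylation of the free allylic alcohol, with no change at either stereocentre.

Step 9
Reactants: 11 (1S,4R)-4-(tert-butyldimethylsilyloxy)cyclopent-2-en-1-yl acetate
Product: 12 (1S,4R)-4-(tert-butyldimethylsilyloxy)cyclopent-2-en-1-ol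
Conditions: K2CO3, MeOH, rt
Reagents that add atoms: none
Why: Base-catalysed transesterification (methanolysis) removes the acetate while the TBS ether is untouched.

Step 10
Reactants: 12 (1S,4R)-4-(tert-butyldimethylsilyloxy)cyclopent-2-en-1-ol
Product: 13 (R)-4-(tert-butyldimethylsilyloxy)cyclopent-2-en-1-one
Conditions: MnO2 (activated, excess), CH2Cl2, 25 °C
Reagents that add atoms: none
Why: Neutral, heterogeneous MnO2 oxidation of the allylic alcohol to the enone does not epimerise or eliminate the silyloxy-bearing stereocentre.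

**Small coupling partners**

Step 11
Reactants: 14 1-bromobut-2-yne
Product: 15 1-iodobut-2-yne
Conditions: NaI, acetone, rt, dark
Reagents that add atoms: sodium iodide, [Na+].[I-]
Why: Finkelstein halide exchange driven by precipitation of NaBr gives the more reactive propargylic iodide.

Step 12
Reactants: 16 hex-5-ynoic acid
Product: 18 hept-5-ynoic acid, via dilithium hex-5-ynoate acetylide 17 (not isolated)
Conditions: n-BuLi (2.1 equiv), THF/DMPU, −78 to −20 °C; MeI, −78 °C to rt; aq. HCl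
Reagents that add atoms: iodomethane, CI
Why: Dianion alkylation, in which the acetylide carbon is far more nucleophilic than the carboxylate oxygen and so is methylated selectively.

**Assembly**

Step 13
Reactants: 8 (3S,1E,5Z)-triethyl[(1-iodoocta-1,5-dien-3-yl)oxy]silane; 13 (R)-4-(tert-butyldimethylsilyloxy)cyclopent-2-en-1-one; 15 1-iodobut-2-yne
Product: 22 (2R,3R,4R)-2-(but-2-yn-1-yl)-4-(tert-butyldimethylsilyloxy)-3-[(3S,1E,5Z)-3-(triethylsilyloxy)octa-1,5-dien-1-yl]cyclopentan-1-one, via vinyllithium 19 (not isolated), via lithium vinylzincate 20 (not isolated), via zinc enolate 21 (not isolated)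
Conditions: t-BuLi (2 equiv), Et2O, −78 °C; Me2Zn, THF, −78 to 0 °C; 13, −78 °C; HMPA, 15 (3 equiv), −78 to −40 °C; aq. NH4Cl
Reagents that add atoms: none
Why: Noyori-type three-component coupling, in which iodine–lithium exchange keeps the E geometry, the zincate adds 1,4 anti to the C4 silyloxy group (sets C12) and the zinc enolate is alkylated by the propargylic iodide anti to the new C12 chain (sets C8), giving the all-trans cyclopentanone.

Step 14
Reactants: 22 (2R,3R,4R)-2-(but-2-yn-1-yl)-4-(tert-butyldimethylsilyloxy)-3-[(3S,1E,5Z)-3-(triethylsilyloxy)octa-1,5-dien-1-yl]cyclopentan-1-one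
Product: 23 (2R,3R,4R)-2-(but-2-yn-1-yl)-4-(tert-butyldimethylsilyloxy)-3-[(3S,1E,5Z)-3-hydroxyocta-1,5-dien-1-yl]cyclopentan-1-one
Conditions: AcOH/THF/H2O (4:4:1), 0 °C to rt, monitored by TLC
Reagents that add atoms: none
Why: Acid-catalysed silyl ether hydrolysis is roughly a hundred times faster for TES than for TBS, so only the C15 hydroxyl is freed and the β-silyloxy ketone is not harmed.

Step 15
Reactants: 23 (2R,3R,4R)-2-(but-2-yn-1-yl)-4-(tert-butyldimethylsilyloxy)-3-[(3S,1E,5Z)-3-hydroxyocta-1,5-dien-1-yl]cyclopentan-1-one; 18 hept-5-ynoic acid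
Product: 24 (3S,1E,5Z)-1-[(1R,2R,5R)-2-(but-2-yn-1-yl)-5-(tert-butyldimethylsilyloxy)-3-oxocyclopentyl]octa-1,5-dien-3-yl hept-5-ynoate
Conditions: DCC, DMAP (cat.), CH2Cl2, 0 °C to rt
Reagents that add atoms: none
Why: Steglich esterification acylates the allylic C15 alcohol with retention, under conditions too mild to eliminate the 11-silyloxy group.

Step 16
Reactants: 24 (3S,1E,5Z)-1-[(1R,2R,5R)-2-(but-2-yn-1-yl)-5-(tert-butyldimethylsilyloxy)-3-oxocyclopentyl]octa-1,5-dien-3-yl hept-5-ynoate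
Product: 25 (8R,11R,12R,15S,13E,17Z)-11-(tert-butyldimethylsilyloxy)-9-oxoprosta-13,17-dien-5-yn-1,15-olide (13-membered cycloalkyne lactone)
Conditions: Mo(≡CC6H4-4-OMe)(OSiPh3)3 (5 mol%), 5 Å MS, toluene (2 mM), 25–50 °C
Reagents that add atoms: none
Why: Ring-closing alkyne metathesis through metallacyclobutadienes joins the two methyl-capped alkynes, is driven by trapping of but-2-yne on the sieves, and leaves alkenes, the ketone, the ester and the silyl ether alone.

Step 17
Reactants: 25 (8R,11R,12R,15S,13E,17Z)-11-(tert-butyldimethylsilyloxy)-9-oxoprosta-13,17-dien-5-yn-1,15-olide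
Product: 26 (8R,11R,12R,15S,5Z,13E,17Z)-11-(tert-butyldimethylsilyloxy)-9-oxoprosta-5,13,17-trien-1,15-olide (PGE3 1,15-lactone 11-TBS ether)
Conditions: H2 (1 atm), Pd/CaCO3 poisoned with Pb(OAc)2, quinoline, EtOAc, 25 °C
Reagents that add atoms: none
Why: Lindlar semihydrogenation delivers hydrogen syn to the alkyne only, giving the 5Z alkene without touching the disubstituted 13E and 17Z alkenes.

Step 18
Reactants: 26 PGE3 1,15-lactone 11-TBS ether
Product: 27 (8R,11R,12R,15S,5Z,13E,17Z)-11-hydroxy-9-oxoprosta-5,13,17-trien-1,15-olide (PGE3 1,15-lactone)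
Conditions: aq. HF (48%), MeCN, 0 °C
Reagents that add atoms: none
Why: Fluoride-driven desilylation under acidic, non-basic conditions frees the 11-hydroxyl without β-elimination or lactone cleavage.

Step 19
Reactants: 27 PGE3 1,15-lactone
Product: 28 (8R,11R,12R,15S,5Z,13E,17Z)-11-acetoxy-9-oxoprosta-5,13,17-trien-1,15-olide (PGE3 1,15-lactone 11-acetate, target)
Conditions: Ac2O, pyridine, 0 °C to rt, short reaction time, no DMAP
Reagents that add atoms: acetic anhydride, CC(=O)OC(C)=O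
Why: Pyridine-mediated O-acetylation of the secondary alcohol proceeds with retention, and the low temperature and weak base keep E1cB loss of acetate to the cyclopentenone in check.

**Compound list**

1 | 3-(trimethylsilyl)prop-2-ynal | C[Si](C)(C)C#CC=O | starting material
2 | (S)-1-(trimethylsilyl)hex-5-en-1-yn-3-ol | C=CC[C@H](O)C#C[Si](C)(C)C | intermediate
3 | (S)-triethyl{[1-(trimethylsilyl)hex-5-en-1-yn-3-yl]oxy}silane | C=CC[C@H](O[Si](CC)(CC)CC)C#C[Si](C)(C)C | intermediate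
4 | (S)-3-(triethylsilyloxy)-5-(trimethylsilyl)pent-4-ynal | O=CC[C@H](O[Si](CC)(CC)CC)C#C[Si](C)(C)C | intermediate
5 | (S,Z)-triethyl{[1-(trimethylsilyl)oct-5-en-1-yn-3-yl]oxy}silane | CC/C=C\C[C@H](O[Si](CC)(CC)CC)C#C[Si](C)(C)C | intermediate
6 | (S,Z)-triethyl(oct-5-en-1-yn-3-yloxy)silane | CC/C=C\C[C@H](O[Si](CC)(CC)CC)C#C | intermediate
7 | chlorobis(cyclopentadienyl)[(3S,1E,5Z)-3-(triethylsilyloxy)octa-1,5-dien-1-yl]zirconium (formed in the flask) | CC/C=C\C[C@H](O[Si](CC)(CC)CC)/C=C/[Zr](Cl)(C1C=CC=C1)C1C=CC=C1 | intermediate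
8 | (3S,1E,5Z)-triethyl[(1-iodoocta-1,5-dien-3-yl)oxy]silane | CC/C=C\C[C@H](O[Si](CC)(CC)CC)/C=C/I | intermediate
9 | cis-cyclopent-4-ene-1,3-diol (meso) | O[C@@H]1C=C[C@H](O)C1 | starting material
10 | (1S,4R)-4-hydroxycyclopent-2-en-1-yl acetate | CC(=O)O[C@@H]1C=C[C@H](O)C1 | intermediate
11 | (1S,4R)-4-(tert-butyldimethylsilyloxy)cyclopent-2-en-1-yl acetate | CC(=O)O[C@@H]1C=C[C@H](O[Si](C)(C)C(C)(C)C)C1 | intermediate
12 | (1S,4R)-4-(tert-butyldimethylsilyloxy)cyclopent-2-en-1-ol | O[C@@H]1C=C[C@H](O[Si](C)(C)C(C)(C)C)C1 | intermediate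
13 | (R)-4-(tert-butyldimethylsilyloxy)cyclopent-2-en-1-one | O=C1C=C[C@H](O[Si](C)(C)C(C)(C)C)C1 | intermediate
14 | 1-bromobut-2-yne | CC#CCBr | starting material
15 | 1-iodobut-2-yne | CC#CCI | intermediate
16 | hex-5-ynoic acid | C#CCCCC(=O)O | starting material
17 | dilithium hex-5-ynoate acetylide (formed in the flask) | [Li+].[Li+].[O-]C(=O)CCCC#[C-] | intermediate
18 | hept-5-ynoic acid | CC#CCCCC(=O)O | intermediate
19 | [(3S,1E,5Z)-3-(triethylsilyloxy)octa-1,5-dien-1-yl]lithium (formed in the flask) | CC/C=C\C[C@H](O[Si](CC)(CC)CC)/C=C/[Li] | intermediate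
20 | lithium dimethyl[(3S,1E,5Z)-3-(triethylsilyloxy)octa-1,5-dien-1-yl]zincate (formed in the flask) | CC/C=C\C[C@H](O[Si](CC)(CC)CC)/C=C/[Zn-](C)C.[Li+] | intermediate
21 | lithium dimethylzincate enolate of (3R,4R)-4-(tert-butyldimethylsilyloxy)-3-[(3S,1E,5Z)-3-(triethylsilyloxy)octa-1,5-dien-1-yl]cyclopentanone (formed in the flask) | CC/C=C\C[C@H](O[Si](CC)(CC)CC)/C=C/[C@H]1[C@H](O[Si](C)(C)C(C)(C)C)CC(O[Zn-](C)C)=C1.[Li+] | intermediate
22 | (2R,3R,4R)-2-(but-2-yn-1-yl)-4-(tert-butyldimethylsilyloxy)-3-[(3S,1E,5Z)-3-(triethylsilyloxy)octa-1,5-dien-1-yl]cyclopentan-1-one | CC/C=C\C[C@H](O[Si](CC)(CC)CC)/C=C/[C@H]1[C@H](O[Si](C)(C)C(C)(C)C)CC(=O)[C@@H]1CC#CC | intermediate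
23 | (2R,3R,4R)-2-(but-2-yn-1-yl)-4-(tert-butyldimethylsilyloxy)-3-[(3S,1E,5Z)-3-hydroxyocta-1,5-dien-1-yl]cyclopentan-1-one | CC/C=C\C[C@H](O)/C=C/[C@H]1[C@H](O[Si](C)(C)C(C)(C)C)CC(=O)[C@@H]1CC#CC | intermediate
24 | (3S,1E,5Z)-1-[(1R,2R,5R)-2-(but-2-yn-1-yl)-5-(tert-butyldimethylsilyloxy)-3-oxocyclopentyl]octa-1,5-dien-3-yl hept-5-ynoate | CC/C=C\C[C@H](OC(=O)CCCC#CC)/C=C/[C@H]1[C@H](O[Si](C)(C)C(C)(C)C)CC(=O)[C@@H]1CC#CC | intermediate
25 | (8R,11R,12R,15S,13E,17Z)-11-(tert-butyldimethylsilyloxy)-9-oxoprosta-13,17-dien-5-yn-1,15-olide | CC/C=C\C[C@H]1/C=C/[C@H]2[C@H](O[Si](C)(C)C(C)(C)C)CC(=O)[C@@H]2CC#CCCCC(=O)O1 | intermediate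
26 | (8R,11R,12R,15S,5Z,13E,17Z)-11-(tert-butyldimethylsilyloxy)-9-oxoprosta-5,13,17-trien-1,15-olide | CC/C=C\C[C@H]1/C=C/[C@H]2[C@H](O[Si](C)(C)C(C)(C)C)CC(=O)[C@@H]2C/C=C\CCCC(=O)O1 | intermediate
27 | PGE3 1,15-lactone, (8R,11R,12R,15S,5Z,13E,17Z)-11-hydroxy-9-oxoprosta-5,13,17-trien-1,15-olide | CC/C=C\C[C@H]1/C=C/[C@H]2[C@H](O)CC(=O)[C@@H]2C/C=C\CCCC(=O)O1 | intermediate
28 | PGE3 1,15-lactone 11-acetate, (8R,11R,12R,15S,5Z,13E,17Z)-11-acetoxy-9-oxoprosta-5,13,17-trien-1,15-olide | CC/C=C\C[C@H]1/C=C/[C@H]2[C@H](OC(C)=O)CC(=O)[C@@H]2C/C=C\CCCC(=O)O1 | target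

**Step count**
Total: 19 steps. Longest linear sequence: 13 steps (steps 1–6, then 13–19).

**Three steps most likely to fail**

Step 13 (three-component coupling). The enolate alkylation can be outrun by proton transfer, polyalkylation or loss of silanolate. The fallback sets out from 8 and 13 and comes back to the route at 22. Zinc enolate 21 is made as in step 13 but trapped with monomeric formaldehyde at −78 °C to give (2S,3R,4R)-2-(hydroxymethyl)-4-(tert-butyldimethylsilyloxy)-3-[(3S,1E,5Z)-3-(triethylsilyloxy)octa-1,5-dien-1-yl]cyclopentan-1-one F1. MsCl and Et3N in CH2Cl2 at 0 °C dehydrate it through the mesylate to (3R,4R)-4-(tert-butyldimethylsilyloxy)-2-methylidene-3-[(3S,1E,5Z)-3-(triethylsilyloxy)octa-1,5-dien-1-yl]cyclopentan-1-one F2. Conjugate addition of Me2AlC≡CMe (from prop-1-ynyllithium and Me2AlCl) to this fixed s-cis enone, protonation and a brief KOAc/MeOH equilibration of C8 to the trans isomer give 22.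

Step 16 (ring-closing alkyne metathesis). The catalyst may be inhibited by the β-silyloxy ketone, or the diyne may oligomerise. The fallback closes the ring at the C1–O15 bond instead; it sets out from 16, 8 and 13 and comes back at 26.
- The dianion of 16 is hydroxymethylated with paraformaldehyde to 7-hydroxyhept-5-ynoic acid F3, esterified (MeOH, cat. H2SO4) to methyl 7-hydroxyhept-5-ynoate F4, and converted with I2, PPh3 and imidazole into methyl 7-iodohept-5-ynoate F5.
- F5 takes the place of 15 in the coupling of 8 with 13 and gives methyl 7-[(1R,2R,3R)-3-(tert-butyldimethylsilyloxy)-5-oxo-2-[(3S,1E,5Z)-3-(triethylsilyloxy)octa-1,5-dien-1-yl]cyclopentyl]hept-5-ynoate F6.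
- Lindlar semihydrogenation gives the corresponding methyl (5Z)-hept-5-enoate F7, and AcOH/THF/H2O removes the TES group to give methyl (5Z)-7-[(1R,2R,3R)-3-(tert-butyldimethylsilyloxy)-2-[(3S,1E,5Z)-3-hydroxyocta-1,5-dien-1-yl]-5-oxocyclopentyl]hept-5-enoate F8.
- An esterase (pig liver esterase, pH 7 phosphate buffer) hydrolyses the methyl ester without β-elimination to the seco acid (5Z)-7-[(1R,2R,3R)-3-(tert-butyldimethylsilyloxy)-2-[(3S,1E,5Z)-3-hydroxyocta-1,5-dien-1-yl]-5-oxocyclopentyl]hept-5-enoic acid F9.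
- Shiina macrolactonisation (2-methyl-6-nitrobenzoic anhydride, DMAP, CH2Cl2, slow addition, 25 °C) gives 26.

Step 19 (acetylation of the β-hydroxy ketone). Base can eliminate the new acetate to the PGA-type enone. The fallback puts the acetate on before the ketone exists; it sets out from 26 and comes back at 28. LiBH(s-Bu)3 in THF at −78 °C reduces the ketone from the less hindered face to (8R,9S,11R,12R,15S,5Z,13E,17Z)-11-(tert-butyldimethylsilyloxy)-9-hydroxyprosta-5,13,17-trien-1,15-olide F10. Aqueous HF in MeCN gives PGF3α 1,15-lactone F11. Ac2O (1.05 equiv) in pyridine at −20 °C acetylates the less hindered 11-hydroxyl to PGF3α 1,15-lactone 11-acetate F12 (any 9-acetate or diacetate is removed by chromatography). Dess–Martin periodinane with NaHCO3 in CH2Cl2 then oxidises C9 under non-basic conditions to 28.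

**Further compounds**
F1 | step 13 | (2S,3R,4R)-2-(hydroxymethyl)-4-(tert-butyldimethylsilyloxy)-3-[(3S,1E,5Z)-3-(triethylsilyloxy)octa-1,5-dien-1-yl]cyclopentan-1-one | CC/C=C\C[C@H](O[Si](CC)(CC)CC)/C=C/[C@H]1[C@H](O[Si](C)(C)C(C)(C)C)CC(=O)[C@@H]1CO
F2 | step 13 | (3R,4R)-4-(tert-butyldimethylsilyloxy)-2-methylidene-3-[(3S,1E,5Z)-3-(triethylsilyloxy)octa-1,5-dien-1-yl]cyclopentan-1-one | CC/C=C\C[C@H](O[Si](CC)(CC)CC)/C=C/[C@H]1[C@H](O[Si](C)(C)C(C)(C)C)CC(=O)C1=C
F3 | step 16 | 7-hydroxyhept-5-ynoic acid | OCC#CCCCC(=O)O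
F4 | step 16 | methyl 7-hydroxyhept-5-ynoate | COC(=O)CCCC#CCO
F5 | step 16 | methyl 7-iodohept-5-ynoate | COC(=O)CCCC#CCI
F6 | step 16 | methyl 7-[(1R,2R,3R)-3-(tert-butyldimethylsilyloxy)-5-oxo-2-[(3S,1E,5Z)-3-(triethylsilyloxy)octa-1,5-dien-1-yl]cyclopentyl]hept-5-ynoate | CC/C=C\C[C@H](O[Si](CC)(CC)CC)/C=C/[C@H]1[C@H](O[Si](C)(C)C(C)(C)C)CC(=O)[C@@H]1CC#CCCCC(=O)OC
F7 | step 16 | methyl (5Z)-7-[(1R,2R,3R)-3-(tert-butyldimethylsilyloxy)-5-oxo-2-[(3S,1E,5Z)-3-(triethylsilyloxy)octa-1,5-dien-1-yl]cyclopentyl]hept-5-enoate | CC/C=C\C[C@H](O[Si](CC)(CC)CC)/C=C/[C@H]1[C@H](O[Si](C)(C)C(C)(C)C)CC(=O)[C@@H]1C/C=C\CCCC(=O)OC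
F8 | step 16 | methyl (5Z)-7-[(1R,2R,3R)-3-(tert-butyldimethylsilyloxy)-2-[(3S,1E,5Z)-3-hydroxyocta-1,5-dien-1-yl]-5-oxocyclopentyl]hept-5-enoate | CC/C=C\C[C@H](O)/C=C/[C@H]1[C@H](O[Si](C)(C)C(C)(C)C)CC(=O)[C@@H]1C/C=C\CCCC(=O)OC
F9 | step 16 | (5Z)-7-[(1R,2R,3R)-3-(tert-butyldimethylsilyloxy)-2-[(3S,1E,5Z)-3-hydroxyocta-1,5-dien-1-yl]-5-oxocyclopentyl]hept-5-enoic acid | CC/C=C\C[C@H](O)/C=C/[C@H]1[C@H](O[Si](C)(C)C(C)(C)C)CC(=O)[C@@H]1C/C=C\CCCC(=O)O
F10 | step 19 | (8R,9S,11R,12R,15S,5Z,13E,17Z)-11-(tert-butyldimethylsilyloxy)-9-hydroxyprosta-5,13,17-trien-1,15-olide | CC/C=C\C[C@H]1/C=C/[C@H]2[C@H](O[Si](C)(C)C(C)(C)C)C[C@H](O)[C@@H]2C/C=C\CCCC(=O)O1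
F11 | step 19 | PGF3α 1,15-lactone, (8R,9S,11R,12R,15S,5Z,13E,17Z)-9,11-dihydroxyprosta-5,13,17-trien-1,15-olide | CC/C=C\C[C@H]1/C=C/[C@H]2[C@H](O)C[C@H](O)[C@@H]2C/C=C\CCCC(=O)O1
F12 | step 19 | PGF3α 1,15-lactone 11-acetate, (8R,9S,11R,12R,15S,5Z,13E,17Z)-11-acetoxy-9-hydroxyprosta-5,13,17-trien-1,15-olide | CC/C=C\C[C@H]1/C=C/[C@H]2[C@H](OC(C)=O)C[C@H](O)[C@@H]2C/C=C\CCCC(=O)O1
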